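**Remark (assumption on the reading of the structure):** the SMILES is read as a 12,6-germacranolide and germacrane numbering is used throughout (ring C1–C10; C11, C12, C13 = lactone α-carbon, lactone carbonyl, exocyclic CH2; C14 = CO2H on C10; C15 = CH3 on C4). Configuration: (6R,7S,8S,9S), 1(10)E, 4Z, both ester side chains (Z) (angelates).

## Analysis of the target

The target is a cis,cis-germacranolide: a ten-membered carbocycle with two trisubstituted olefins that are both cis within the ring (C2/C9 cis at C1=C10, which is E by CIP only because of the C14 carboxyl; C3/C6 cis at C4=C5, Z). The ring is trans-fused at C6/C7 to an α-methylene-γ-butyrolactone (O on C6, C11=C13 exocyclic). C6–C9 form a contiguous stereotetrad: O6 and the C7–C11 bond are trans on the lactone, the C7–C11 bond and O8 are on the same face of the carbocycle, and the 8,9-diol is trans (threo). The sensitive groups are the α-methylene lactone (Michael acceptor), the two angelates (isomerise to tiglates with nucleophiles, base, heat or triplet sensitisers), the free acrylic acid, the allylic lactone C6–O bond, and the cis,cis-cyclodeca-1,5-diene itself (Cope rearrangement on heating, so nothing after ring closure should exceed about 40 °C). The difficulty is the combination of a strained medium ring, two ring-cis trisubstituted olefins whose geometry no ring closure guarantees, and four adjacent stereocentres. The feature the route exploits is C8: an oxygenated carbon whose neighbour C9 is also oxygenated and whose other neighbour C7 is the β-carbon of the lactone carbonyl (C12–C11–C7), with C11 carrying the exocyclic C13. This is the retron of a nucleophilic α-alkoxy radical at C8 that adds to C7 of a butenolide and expels a leaving group from C13. At the same time C8–C9–C10 with their two trans oxygens are three of the four carbons of tartaric acid, so the fourth carbon can serve as a carboxyl that is lost as CO2 when the radical is formed.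

## Retrosynthetic reasoning

**23 from 22, 20 and 19.** The C14 acid is unmasked last from its 2-(trimethylsilyl)ethyl ester 22, because a free acid would interfere with acylation. The two angelates are put on diol 20 with angelic acid 21 only after the ring exists, since they would not survive the photochemical key step without Z-to-E isomerisation. Diol 20 comes from acetonide 19, so C8–O and C9–O travel as the tartrate acetonide.

**19 from 18 (key disconnection).** The C7–C8 bond and the C13–O bond are cut. Going forward, seco acid 18 loses its C8 carboxyl as a one-carbon gas, the C8 radical closes the ten-membered ring onto C7 of the butenolide, and acetate leaves from C13. This cut is chosen because C7 and C8 are then each set from their own neighbour (C6 and C9), so no 1,2-induction across the C7–C8 bond is needed. It also creates the ring, two stereocentres and the exocyclic methylene in one operation from an acyclic chain that already holds both ring-cis olefins.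

**18 from 17 and 12.** The C1=C10 bond is cut by cross-metathesis. The required geometry (C2 cis to C9) is the thermodynamic E-enoate, so an intermolecular metathesis can deliver it. The cut divides the molecule into a tartrate half 17 (C8–C10, C14) and a butenolide half 12 (C1–C7, C11–C13, C15), each with one preset stereocentre.

**12 from 11, 8, 6 and 7.** The acetate 12 comes from hydroxymethyl butenolide 11. Butenolide 11 arises from γ-hydroxy ynoate 8 by syn-hydroalumination, C-hydroxymethylation at C11 and lactonisation. Ynoate 8 is cut at C6–C7 into enal 6 and methyl propiolate 7; a catalytic enantioselective alkynylation sets C6, the only stereocentre made by catalysis.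

**6 from 5, 3, 4 and 1.** The 4Z olefin is not left to a ring closure. It is fixed at the start by trans-hydroalumination/iodination of but-2-yn-1-ol 1 to iodide 3 and stereoretentive coupling with Grignard reagent 4 to dienol 5, which is oxidised to 6.

**17 from 16, 15 and 13.** The tartrate-derived diester 13 supplies C8 and C9 with the correct trans relationship and absolute configuration. One ester carbon becomes C10 by reduction and alkyne homologation (15); carbonylation of the alkyne installs C14 (16). The other ester is kept as the carboxyl that is extruded in the key step (17).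

## Alternatives that were turned down

**Alternative 1:** C6–C7 by intramolecular Nozaki–Hiyama–Kishi/Barbier allylation with lactonisation (the textbook route for germacranolides). The seco bromo aldehyde A1 would be treated with CrCl2 (divalent chromium) at high dilution and would give 22 directly. It was turned down as the key step for three reasons. It is the route most chemists would draw first. Both new centres arise in one transition state, in which the cis/trans lactone relation depends on the geometry and equilibration of the allylchromium and the relation to C8 on a second, independent preference, so the result rests on double matching inside a strained ten-membered transition state. And A1 carries at once a (Z)-enal prone to Z/E isomerisation, an allylic bromide and two Michael acceptors, with no saving in steps. A variant of it is kept as the fallback for the key step.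

**Alternative 2:** C4=C5 by ring-closing metathesis of the seco triene A2 (lactone and C1=C10 enoate in place, vinyl on C6, isopropenyl-type terminus at C4), which would give 19. It was turned down because a trisubstituted olefin would have to form inside a ten-membered ring whose 4E and 4Z forms are both unstrained enough to exist. The decisive Z geometry would therefore be left to the catalyst, whereas the chosen route fixes it in step 1. The closure also competes with dimerisation, and A2 needs as many steps as 18.

**Alternative 3:** C6–C7 by [2,3]-Wittig ring contraction of the 13-membered diallyl ether A3 (ether oxygen between C6 and C13), a known way to cyclodeca-1,5-dienols. It was turned down on mechanistic grounds. C7 is attacked here as an electrophilic allyl terminus by the C6 carbanion, and the allylic C8–O bond prefers to lie anti to the forming bond (Felkin–Anh-type). This places C6 anti to O8 and leads to the 6,7-bis-epimeric triol A4, not to the natural 7,8 relationship. In addition, the alkyllithium base forces both carboxyl carbons (C12, C14) to travel as alcohols, which costs about four redox and protecting-group steps, and the allylic α-oxy methines C8–H and C9–H compete for deprotonation.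

Key step: step 11

## Route

**Step 1**
Reactants: 1 but-2-yn-1-ol
Product: 3 (2Z)-3-iodobut-2-en-1-ol, via cyclic alkenylalanate 2 (not isolated)
Conditions: NaAlH2(OCH2CH2OMe)2 (1.5 equiv), THF, 0 °C to rt; then I2, −78 to 0 °C
Reagents that add atoms: iodine, II
Why: Hydroxyl-directed trans-hydroalumination puts aluminium on C3 anti to the new C2–H, and iodinolysis with retention gives the Z-iodide; this fixes the later 4Z geometry (the methyl of 1 is C15, its CH2O is C6–O6).

**Step 2**
Reactants: 3 (2Z)-3-iodobut-2-en-1-ol; 4 but-3-enylmagnesium bromide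
Product: 5 (2Z)-3-methylhepta-2,6-dien-1-ol
Conditions: 4 (3 equiv), Pd(dppf)Cl2 (3 mol%), THF, 0 °C to rt
Reagents that add atoms: none
Why: Kumada–Corriu coupling of an alkenyl iodide goes with retention, so the butenyl chain (C3, C2, C1 and a sacrificial CH2) ends up cis to C6; one equivalent of 4 is consumed by the hydroxyl.

**Step 3**
Reactants: 5 (2Z)-3-methylhepta-2,6-dien-1-ol
Product: 6 (2Z)-3-methylhepta-2,6-dienal
Conditions: activated MnO2 (15 equiv), CH2Cl2, rt; used at once
Reagents that add atoms: none
Why: Chemoselective allylic oxidation should give the neral-type (Z)-enal without touching the isolated olefins; immediate use limits Z-to-E isomerisation.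

**Step 4**
Reactants: 6 (2Z)-3-methylhepta-2,6-dienal; 7 methyl propiolate
Product: 8 methyl (4R,5Z)-4-hydroxy-6-methyldeca-5,9-dien-2-ynoate
Conditions: ProPhenol ligand (10 mol%, antipode chosen for the 4R carbinol), Me2Zn (3 equiv), Ph3PO (20 mol%), 7 (3 equiv), toluene, 4 °C
Reagents that add atoms: none
Why: Dinuclear zinc–ProPhenol-catalysed enantioselective alkynylation of an α,β-unsaturated aldehyde with the zinc acetylide of 7 sets C6, the only stereocentre made by catalysis; the ester and both olefins are inert.

**Step 5**
Reactants: 8 methyl (4R,5Z)-4-hydroxy-6-methyldeca-5,9-dien-2-ynoate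
Product: 11 (5R)-3-(hydroxymethyl)-5-[(1Z)-2-methylhexa-1,5-dien-1-yl]furan-2(5H)-one, via α-aluminio enoate 9 (not isolated), via hydroxymethyl hydroxy ester 10 (not isolated)
Conditions: i-Bu2AlH (2.4 equiv), HMPA/THF, 0 °C; then CH2O (gas from cracked paraformaldehyde), 0 °C to rt; Rochelle salt work-up; PPTS (cat.), CH2Cl2, rt
Reagents that add atoms: formaldehyde, C=O
Why: Conjugate syn-hydroalumination of the ynoate (hydride to C7, aluminium to C11, the carbinol carried as its aluminium alkoxide) gives the α-aluminio enoate with C6 cis to the ester; formaldehyde then hydroxymethylates C11 (C13), and the cis γ-hydroxy ester lactonises to the butenolide.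

**Step 6**
Reactants: 11 (5R)-3-(hydroxymethyl)-5-[(1Z)-2-methylhexa-1,5-dien-1-yl]furan-2(5H)-one
Product: 12 [(5R)-5-[(1Z)-2-methylhexa-1,5-dien-1-yl]-2-oxo-2,5-dihydrofuran-3-yl]methyl acetate
Conditions: Ac2O, pyridine, CH2Cl2, 0 °C
Reagents that add atoms: acetic anhydride, CC(=O)OC(C)=O
Why: Acetylation turns O–C13 into the leaving group that the key step expels; pyridine without a nucleophilic catalyst avoids SN2′ attack and epimerisation at the acidic C6–H.

**Step 7**
Reactants: 13 dimethyl (4R,5R)-2,2-dimethyl-1,3-dioxolane-4,5-dicarboxylate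
Product: 15 methyl (4R,5S)-5-ethynyl-2,2-dimethyl-1,3-dioxolane-4-carboxylate, via aldehyde ester 14 (not isolated)
Conditions: i-Bu2AlH (1.05 equiv), CH2Cl2, −78 °C; then MeOH, K2CO3, dimethyl (1-diazo-2-oxopropyl)phosphonate, −78 °C to rt
Reagents that add atoms: dimethyl (1-diazo-2-oxopropyl)phosphonate, COP(=O)(OC)C(=[N+]=[N-])C(C)=O
Why: One equivalent of hydride stops at the aluminium hemiacetal of one ester of the C2-symmetric diester (either ester gives the same product), and the aldehyde released by methanol undergoes Seyferth–Gilbert homologation (Ohira–Bestmann reagent) to the alkyne whose inner carbon is C10. The mono-reduction is statistical, so unreacted 13 is recycled.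

**Step 8**
Reactants: 15 methyl (4R,5S)-5-ethynyl-2,2-dimethyl-1,3-dioxolane-4-carboxylate
Product: 16 methyl (4R,5S)-2,2-dimethyl-5-{3-oxo-3-[2-(trimethylsilyl)ethoxy]prop-1-en-2-yl}-1,3-dioxolane-4-carboxylate
Conditions: Pd(OAc)2 (1 mol%), 2-(diphenylphosphino)pyridine (8 mol%), MeSO3H (4 mol%), CO (20 bar), 2-(trimethylsilyl)ethanol (3 equiv), toluene, 50 °C
Reagents that add atoms: carbon monoxide, [C-]#[O+]; 2-(trimethylsilyl)ethanol, C[Si](C)(C)CCO
Why: Palladium/2-pyridylphosphine-catalysed Markovnikov hydroalkoxycarbonylation of the terminal alkyne gives the 2-substituted acrylate, so C14 enters as a fluoride-labile ester; excess pyridylphosphine buffers the acid so that the acetonide should survive.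

**Step 9**
Reactants: 16 methyl (4R,5S)-2,2-dimethyl-5-{3-oxo-3-[2-(trimethylsilyl)ethoxy]prop-1-en-2-yl}-1,3-dioxolane-4-carboxylate
Product: 17 (4R,5S)-2,2-dimethyl-5-{3-oxo-3-[2-(trimethylsilyl)ethoxy]prop-1-en-2-yl}-1,3-dioxolane-4-carboxylic acid
Conditions: LiOH (1.1 equiv), THF/H2O, 0 °C; then dilute HCl to pH 3 at 0 °C
Reagents that add atoms: lithium hydroxide, [Li+].[OH-]
Why: The inductively activated α-alkoxy methyl ester should be saponified much faster than the hindered conjugated silylethyl ester; any epimerisation at C8 is irrelevant because this centre becomes a radical in step 11.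

**Step 10**
Reactants: 17 (4R,5S)-2,2-dimethyl-5-{3-oxo-3-[2-(trimethylsilyl)ethoxy]prop-1-en-2-yl}-1,3-dioxolane-4-carboxylic acid; 12 [(5R)-5-[(1Z)-2-methylhexa-1,5-dien-1-yl]-2-oxo-2,5-dihydrofuran-3-yl]methyl acetate
Product: 18 seco acid: (4R,5S)-5-[(1E,5Z)-6-[(2R)-4-(acetoxymethyl)-5-oxo-2,5-dihydrofuran-2-yl]-5-methyl-1-{[2-(trimethylsilyl)ethoxy]carbonyl}hexa-1,5-dien-1-yl]-2,2-dimethyl-1,3-dioxolane-4-carboxylic acid
Conditions: second-generation Hoveyda–Grubbs catalyst (5 mol%), 17 (2 equiv), CH2Cl2, 40 °C
Reagents that add atoms: none
Why: Cross-metathesis of the monosubstituted olefin of 12 with the 2-substituted acrylate of 17 (used in excess; it does not homodimerise) should form the trisubstituted C1=C10 enoate with the chain trans to the ester, i.e. C2 cis to C9; the trisubstituted olefins and the butenolide are inert.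

**Step 11**
Reactants: 18 seco acid
Product: 19 2-(trimethylsilyl)ethyl (6R,7S,8S,9S,1(10)E,4Z)-8,9-(isopropylidenedioxy)germacra-1(10),4,11(13)-trien-12,6-olid-14-oate
Conditions: [Ir{dF(CF3)ppy}2(dtbbpy)]PF6 (2 mol%), K2HPO4 (1.2 equiv), degassed DMF (2 mM), 450 nm LEDs, 25 °C
Reagents that add atoms: none
Why: Proposed new method: a photoredox decarboxylative radical macrocyclisation with addition–elimination, in which the excited trivalent iridium complex oxidises the C8 carboxylate, loss of CO2 leaves the nucleophilic dioxolan-4-yl radical at C8, this adds to C7 (the β-carbon of the butenolide), the C11 radical is reduced by divalent iridium to the lactone enolate and the enolate expels acetate from C13 to give the exocyclic methylene; the closest known reaction types are intermolecular decarboxylative Giese additions of α-oxy acids to butenolides and acrylates, radical addition–elimination on 2-(acyloxymethyl)acrylates and decarboxylative radical macrocyclisations of peptides, none of which has closed a ten-membered carbocycle. The carbocycle closes in the 10-exo-trig mode, with the lactone and dioxolane rings already in place. C7 is controlled by C6: the radical should enter the butenolide face opposite to the C5 alkenyl substituent, which gives the trans-fused lactone. C8 is controlled by C9: dioxolan-4-yl radicals react anti to the substituent on the neighbouring ring carbon, which gives the trans-dioxolane, so the C7/C8 relationship follows from the two preset centres and needs no induction across the new bond. The step needs the cyclisation to outrun hydrogen abstraction, bimolecular addition and 1,2-migration of the alkenyl group from C9 to C8; the eight-atom tether is folded by the two olefins that already have the ring-cis geometry, the polarity is matched, the α-alkoxy radical cannot be reduced by the catalyst, and high dilution suppresses bimolecular paths. Loss of acetate makes the addition irreversible.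

**Step 12**
Reactants: 19 ten-membered lactone acetonide
Product: 20 2-(trimethylsilyl)ethyl (6R,7R,8S,9S,1(10)E,4Z)-8,9-dihydroxygermacra-1(10),4,11(13)-trien-12,6-olid-14-oate
Conditions: AcOH/H2O (4:1), 40 °C
Reagents that add atoms: none
Why: Acid hydrolysis of the strained trans-fused dioxolane; the 1(10)-olefin is an electron-poor enoate, which should suppress transannular cyclisation under this mild acid.

**Step 13**
Reactants: 20 diol; 21 angelic acid [(2Z)-2-methylbut-2-enoic acid]
Product: 22 2-(trimethylsilyl)ethyl (6R,7S,8S,9S,1(10)E,4Z)-8,9-bis{[(2Z)-2-methylbut-2-enoyl]oxy}germacra-1(10),4,11(13)-trien-12,6-olid-14-oate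
Conditions: 21 (4 equiv), 2,4,6-trichlorobenzoyl chloride, Et3N, toluene, rt; then 20, DMAP, toluene, rt to 40 °C
Reagents that add atoms: none
Why: Yamaguchi esterification through the mixed anhydride acylates both secondary hydroxyls without an acyl chloride or ketene stage, the conditions under which angelates isomerise least to tiglates.

**Step 14**
Reactants: 22 bis-angelate silylethyl ester
Product: 23 target, (6R,7S,8S,9S,1(10)E,4Z)-8,9-bis{[(2Z)-2-methylbut-2-enoyl]oxy}germacra-1(10),4,11(13)-trien-12,6-olid-14-oic acid
Conditions: TBAF (2 equiv), THF, 0 °C; dilute HCl work-up at 0 °C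
Reagents that add atoms: none
Why: Fluoride-induced β-elimination of the 2-(trimethylsilyl)ethyl ester should free the C14 acid while leaving the angelates, the α-methylene lactone and the cis,cis-diene untouched.

## Compound list

1 | but-2-yn-1-ol | CC#CCO | starting material
2 | sodium cyclic alkenylalanate (O–Al chelate, Al on C3) from 1 | [Na+].CC1=CCO[Al-]1(OCCOC)OCCOC | intermediate
3 | (2Z)-3-iodobut-2-en-1-ol | C/C(I)=C/CO | intermediate
4 | but-3-enylmagnesium bromide | C=CCC[Mg]Br | starting material
5 | (2Z)-3-methylhepta-2,6-dien-1-ol | C=CCC/C(C)=C\CO | intermediate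
6 | (2Z)-3-methylhepta-2,6-dienal | C=CCC/C(C)=C\C=O | intermediate
7 | methyl propiolate | COC(=O)C#C | starting material
8 | methyl (4R,5Z)-4-hydroxy-6-methyldeca-5,9-dien-2-ynoate | COC(=O)C#C[C@H](O)/C=C(/C)CCC=C | intermediate
9 | α-(diisobutylalumanyl) enoate, O-diisobutylaluminium alkoxide (C6 cis to the ester) | COC(=O)/C([Al](CC(C)C)CC(C)C)=C\[C@H](O[Al](CC(C)C)CC(C)C)/C=C(/C)CCC=C | intermediate
10 | methyl (2Z,4R,5Z)-4-hydroxy-2-(hydroxymethyl)-6-methyldeca-2,5,9-trienoate | COC(=O)/C(CO)=C\[C@H](O)/C=C(/C)CCC=C | intermediate
11 | (5R)-3-(hydroxymethyl)-5-[(1Z)-2-methylhexa-1,5-dien-1-yl]furan-2(5H)-one | OCC1=C[C@@H](/C=C(/C)CCC=C)OC1=O | intermediate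
12 | [(5R)-5-[(1Z)-2-methylhexa-1,5-dien-1-yl]-2-oxo-2,5-dihydrofuran-3-yl]methyl acetate | CC(=O)OCC1=C[C@@H](/C=C(/C)CCC=C)OC1=O | intermediate
13 | dimethyl (4R,5R)-2,2-dimethyl-1,3-dioxolane-4,5-dicarboxylate (from L-tartaric acid) | COC(=O)[C@@H]1OC(C)(C)O[C@H]1C(=O)OC | starting material
14 | methyl (4R,5R)-5-formyl-2,2-dimethyl-1,3-dioxolane-4-carboxylate | COC(=O)[C@@H]1OC(C)(C)O[C@H]1C=O | intermediate
15 | methyl (4R,5S)-5-ethynyl-2,2-dimethyl-1,3-dioxolane-4-carboxylate | COC(=O)[C@@H]1OC(C)(C)O[C@H]1C#C | intermediate
16 | methyl (4R,5S)-2,2-dimethyl-5-{3-oxo-3-[2-(trimethylsilyl)ethoxy]prop-1-en-2-yl}-1,3-dioxolane-4-carboxylate | COC(=O)[C@@H]1OC(C)(C)O[C@H]1C(=C)C(=O)OCC[Si](C)(C)C | intermediate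
17 | (4R,5S)-2,2-dimethyl-5-{3-oxo-3-[2-(trimethylsilyl)ethoxy]prop-1-en-2-yl}-1,3-dioxolane-4-carboxylic acid | OC(=O)[C@@H]1OC(C)(C)O[C@H]1C(=C)C(=O)OCC[Si](C)(C)C | intermediate
18 | seco acid: (4R,5S)-5-[(1E,5Z)-6-[(2R)-4-(acetoxymethyl)-5-oxo-2,5-dihydrofuran-2-yl]-5-methyl-1-{[2-(trimethylsilyl)ethoxy]carbonyl}hexa-1,5-dien-1-yl]-2,2-dimethyl-1,3-dioxolane-4-carboxylic acid | OC(=O)[C@@H]1OC(C)(C)O[C@H]1/C(C(=O)OCC[Si](C)(C)C)=C\CC/C(C)=C\[C@H]2OC(=O)C(COC(C)=O)=C2 | intermediate
19 | 2-(trimethylsilyl)ethyl (6R,7S,8S,9S,1(10)E,4Z)-8,9-(isopropylidenedioxy)germacra-1(10),4,11(13)-trien-12,6-olid-14-oate | C=C1C(=O)O[C@@H]2/C=C(/C)CC/C=C(/C(=O)OCC[Si](C)(C)C)[C@@H]3OC(C)(C)O[C@H]3[C@@H]12 | intermediate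
20 | 2-(trimethylsilyl)ethyl (6R,7R,8S,9S,1(10)E,4Z)-8,9-dihydroxygermacra-1(10),4,11(13)-trien-12,6-olid-14-oate | C=C1C(=O)O[C@@H]2/C=C(/C)CC/C=C(/C(=O)OCC[Si](C)(C)C)[C@H](O)[C@@H](O)[C@@H]12 | intermediate
21 | angelic acid, (2Z)-2-methylbut-2-enoic acid | C/C=C(/C)C(=O)O | starting material
22 | 2-(trimethylsilyl)ethyl (6R,7S,8S,9S,1(10)E,4Z)-8,9-bis{[(2Z)-2-methylbut-2-enoyl]oxy}germacra-1(10),4,11(13)-trien-12,6-olid-14-oate | C=C1C(=O)O[C@@H]2/C=C(/C)CC/C=C(/C(=O)OCC[Si](C)(C)C)[C@H](OC(=O)/C(C)=C\C)[C@@H](OC(=O)/C(C)=C\C)[C@@H]12 | intermediate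
23 | CNP0154468.1, (6R,7S,8S,9S,1(10)E,4Z)-8,9-bis{[(2Z)-2-methylbut-2-enoyl]oxy}germacra-1(10),4,11(13)-trien-12,6-olid-14-oic acid | C=C1C(=O)O[C@@H]2/C=C(/C)CC/C=C(/C(=O)O)[C@H](OC(=O)/C(C)=C\C)[C@@H](OC(=O)/C(C)=C\C)[C@@H]12 | target

## Step count and least certain steps

Total: 14 steps. Longest linear sequence: 11 steps (steps 1–6 and 10–14); the tartrate branch (steps 7–9) joins at step 10.

**Step 11 (key step, proposed new method).** The most likely failure is that the C8 radical is consumed by hydrogen abstraction or bimolecular addition before the slow ten-membered closure. Further risks are migration of the alkenyl unit from C9 to C8 through a cyclopropylcarbinyl radical, loss of configuration at the acidic C6–H of the γ-alkenyl butenolide under base or triplet sensitisation, and entry on the wrong butenolide face. The fallback uses known chemistry, sets out from 16 and 6 and returns at 19. The methyl ester of 16 is reduced with i-Bu2AlH (1.0 equiv, −78 °C) to 2-(trimethylsilyl)ethyl 2-[(4S,5R)-5-formyl-2,2-dimethyl-1,3-dioxolan-4-yl]prop-2-enoate F1. A Morita–Baylis–Hillman reaction with methyl acrylate and DABCO gives the allylic alcohol methyl 2-{hydroxy[dioxolanyl]methyl}prop-2-enoate F2 (both carbinol epimers serve). PBr3 converts it with allylic transposition into the (Z)-2-(bromomethyl)enoate F3. Cross-metathesis of the silylethyl acrylate unit of F3 with the terminal olefin of 6 gives the seco bromo aldehyde F4. CrCl2 (divalent chromium) at high dilution then closes C6–C7 by intramolecular Nozaki–Hiyama–Kishi allylation, and the chromium alkoxide lactonises onto the methyl ester to give 19.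

**Step 5.** The α-aluminio enoate may isomerise through its allenolate before it is trapped (then no lactonisation), the ester may be reduced, or capture by formaldehyde may be poor. The fallback sets out from 8 and returns at 11. Hydrostannation of 8 with Bu3SnH and Pd(PPh3)2Cl2 (divalent palladium precatalyst) places tin on C11 syn to the new C7–H, and the hydroxy ester lactonises to (5R)-5-[(1Z)-2-methylhexa-1,5-dien-1-yl]-3-(tributylstannyl)furan-2(5H)-one F5. Iodine gives (5R)-3-iodo-5-[(1Z)-2-methylhexa-1,5-dien-1-yl]furan-2(5H)-one F6. Stille coupling of F6 with (tributylstannyl)methanol and Pd(PPh3)4 (zerovalent palladium) gives 11.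

**Step 8.** The acid co-catalyst may cleave the acetonide, or the branched selectivity of the carbonylation may be low on this propargylic ether. The fallback sets out from 15 and returns at 16. Markovnikov hydrostannation of 15 with Bu3SnH and Mo(CO)3(CNt-Bu)3 gives methyl 2,2-dimethyl-5-[1-(tributylstannyl)ethenyl]-1,3-dioxolane-4-carboxylate F7 (dioxolane configuration as in 15). Iodine gives methyl 5-(1-iodoethenyl)-2,2-dimethyl-1,3-dioxolane-4-carboxylate F8. Alkoxycarbonylation of F8 with CO, 2-(trimethylsilyl)ethanol, Et3N and Pd(PPh3)4 gives 16.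

**Step 13.** The angelate may isomerise to the tiglate during the slow acylation of the hindered C8 hydroxyl, or the second acylation may stay incomplete. The fallback sets out from 20 and returns at 22. Both hydroxyls are acylated with 2-(diphenoxyphosphoryl)propanoic acid (DCC, DMAP) to give the bis(phosphonopropanoate) F9. A Z-selective Ando-type Horner–Wadsworth–Emmons reaction of F9 with acetaldehyde (NaI, DBU, THF, −78 to 0 °C) then builds both angelates in place and gives 22.

## Further compounds

F1 | step 11 | 2-(trimethylsilyl)ethyl 2-[(4S,5R)-5-formyl-2,2-dimethyl-1,3-dioxolan-4-yl]prop-2-enoate | O=C[C@@H]1OC(C)(C)O[C@H]1C(=C)C(=O)OCC[Si](C)(C)C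
F2 | step 11 | methyl 2-{hydroxy[2,2-dimethyl-5-{3-oxo-3-[2-(trimethylsilyl)ethoxy]prop-1-en-2-yl}-1,3-dioxolan-4-yl]methyl}prop-2-enoate (dioxolane configuration as in 16, carbinol epimers) | COC(=O)C(=C)C(O)[C@@H]1OC(C)(C)O[C@H]1C(=C)C(=O)OCC[Si](C)(C)C
F3 | step 11 | methyl (2Z)-2-(bromomethyl)-3-[2,2-dimethyl-5-{3-oxo-3-[2-(trimethylsilyl)ethoxy]prop-1-en-2-yl}-1,3-dioxolan-4-yl]prop-2-enoate (dioxolane configuration as in 16) | COC(=O)/C(CBr)=C/[C@@H]1OC(C)(C)O[C@H]1C(=C)C(=O)OCC[Si](C)(C)C
F4 | step 11 | seco bromo aldehyde: C6 (Z)-enal, (1(10)E) silylethyl enoate, 8,9-acetonide, C7=C11 (Z)-2-(bromomethyl)enoate methyl ester | O=C/C=C(/C)CC/C=C(/C(=O)OCC[Si](C)(C)C)[C@@H]1OC(C)(C)O[C@H]1/C=C(\CBr)C(=O)OC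
F5 | step 5 | (5R)-5-[(1Z)-2-methylhexa-1,5-dien-1-yl]-3-(tributylstannyl)furan-2(5H)-one | CCCC[Sn](CCCC)(CCCC)C1=C[C@@H](/C=C(/C)CCC=C)OC1=O
F6 | step 5 | (5R)-3-iodo-5-[(1Z)-2-methylhexa-1,5-dien-1-yl]furan-2(5H)-one | IC1=C[C@@H](/C=C(/C)CCC=C)OC1=O
F7 | step 8 | methyl 2,2-dimethyl-5-[1-(tributylstannyl)ethenyl]-1,3-dioxolane-4-carboxylate (configuration as in 15) | COC(=O)[C@@H]1OC(C)(C)O[C@H]1C(=C)[Sn](CCCC)(CCCC)CCCC
F8 | step 8 | methyl 5-(1-iodoethenyl)-2,2-dimethyl-1,3-dioxolane-4-carboxylate (configuration as in 15) | COC(=O)[C@@H]1OC(C)(C)O[C@H]1C(I)=C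
F9 | step 13 | 8,9-bis[2-(diphenoxyphosphoryl)propanoate] of 20 (phosphonate α-carbons unassigned) | C=C1C(=O)O[C@@H]2/C=C(/C)CC/C=C(/C(=O)OCC[Si](C)(C)C)[C@H](OC(=O)C(C)P(=O)(Oc3ccccc3)Oc3ccccc3)[C@@H](OC(=O)C(C)P(=O)(Oc3ccccc3)Oc3ccccc3)[C@@H]12
A1 | alternative 1 | seco bromo aldehyde with both angelates in place: C6 (Z)-enal, (1(10)E) silylethyl enoate, (8S,9S)-bis-angelate, C7=C11 (Z)-2-(bromomethyl)enoate methyl ester | O=C/C=C(/C)CC/C=C(/C(=O)OCC[Si](C)(C)C)[C@H](OC(=O)/C(C)=C\C)[C@@H](OC(=O)/C(C)=C\C)/C=C(\CBr)C(=O)OC
A2 | alternative 2 | seco triene: trans-α-methylene lactone with vinyl on C6, 8,9-acetonide, (1(10)E) silylethyl enoate, C4 as 2-propenyl terminus | C=C1C(=O)O[C@H](C=C)[C@H]1[C@@H]2OC(C)(C)O[C@H]2/C(C(=O)OCC[Si](C)(C)C)=C\CCC(C)=C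
A3 | alternative 3 | 13-membered diallyl ether diol (ring O between C6 and C13; 4Z; C2 cis to C9; C8 trans to C13; 8,9-acetonide; C12 and C14 as CH2OH) | O1C/C=C(/C)CC/C=C(/CO)[C@@H]2OC(C)(C)O[C@H]2/C=C(\CO)C1
A4 | alternative 3 | 6,7-bis-epimeric cyclodecadiene triol (6S,7R with 8S,9S) expected from the ring contraction of A3 | C=C(CO)[C@@H]1[C@@H](O)/C=C(/C)CC/C=C(/CO)[C@@H]2OC(C)(C)O[C@@H]12
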